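**Assumption:** the tertiary carbinol is set by non-chelation (polar Felkin–Anh) addition to an α-alkoxy ketone. I expect this to give the configuration drawn, but it is the least certain stereochemical step.

## Retrosynthetic overview
1. Target **15** comes from acetonide removal of the enone acetonide **14**.
2. **14** comes from intramolecular aldol condensation of the δ-keto-aldehyde **13**. This is the only ring formed; the C–D bond closes the cyclohexenone.
3. The quaternary carbinol carbon comes from 1-ethoxyvinyl-anion addition (an acetyl-anion equivalent) to the α-alkoxy ketone **9**.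
4. **9** comes from the Weinreb amide of L-tartrate, which supplies the trans-diol stereocentres, plus the (Z)-heptadec-8-enyl Grignard made from **4**. **4** is built from 1-decyne and 1,7-dibromoheptane, with Lindlar reduction to set the Z-alkene.

## Route

**Step 1**
Reactants: **1** 1-decyne; **2** 1,7-dibromoheptane
Product: **3** 1-bromoheptadec-8-yne
Conditions: n-BuLi, THF/HMPA, −78 °C → rt; then **2** (3 equiv)
Reagents that add atoms: none (n-BuLi only deprotonates)
Why: SN2 alkylation of the lithium acetylide with excess dibromide gives the mono-alkylated bromide, and no stereocentre is involved.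

**Step 2**
Reactants: **3**
Product: **4** (Z)-1-bromoheptadec-8-ene
Conditions: H2 (1 atm), Lindlar catalyst, quinoline, EtOAc, rt
Reagents that add atoms: none (only H added)
Why: syn-semihydrogenation of the alkyne gives the Z-alkene, and the primary bromide survives.

**Step 3**
Reactants: **5** dimethyl 2,3-O-isopropylidene-L-tartrate
Product: **6** methyl (4R,5S)-5-(hydroxymethyl)-2,2-dimethyl-1,3-dioxolane-4-carboxylate
Conditions: NaBH4 (0.6 equiv), EtOH, 0 °C
Reagents that add atoms: none
Why: chemoselective mono-reduction of the C2-symmetric diester desymmetrises it. The trans-diol stereocentres (E and F) come unchanged from L-tartrate.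

**Step 4**
Reactants: **6**
Product: **7** TBS ether of **6**
Conditions: TBSCl, imidazole, DMF, rt
Reagents that add atoms: TBSCl, CC(C)(C)[Si](C)(C)Cl
Why: silylation of the primary alcohol masks it as a latent aldehyde.

**Step 5**
Reactants: **7**
Product: **8** Weinreb amide
Conditions: MeNH(OMe)·HCl, i-PrMgCl, THF, −20 → 0 °C
Reagents that add atoms: N,O-dimethylhydroxylamine hydrochloride, CNOC.Cl
Why: magnesium-amide aminolysis converts the ester into an amide that stops cleanly at the ketone in the next step.

**Step 6**
Reactants: **8**; **4** (as its Grignard reagent)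
Product: **9** (Z)-1-[(4R,5S)-5-(TBSoxymethyl)-2,2-dimethyl-1,3-dioxolan-4-yl]octadec-9-en-1-one
Conditions: Mg, THF, rt to form RMgBr from **4**; add **8**, THF, 0 °C → rt
Reagents that add atoms: none (the R group comes from **4**; Mg is lost as a bromide salt)
Why: Weinreb ketone synthesis gives the ketone through a stable chelated intermediate, without over-addition, and leaves the Z-alkene intact.

**Step 7**
Reactants: **9**
Product: **10** tertiary alcohol enol ether, (R)-configured at the carbinol carbon
Conditions: 1-ethoxyvinyllithium (ethyl vinyl ether, t-BuLi, THF, −78 → 0 °C), then **9**, THF, −78 °C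
Reagents that add atoms: ethyl vinyl ether, C=COCC
Why: the organolithium adds by non-chelation Felkin–Anh attack, anti to the α-C–O bond of the tartrate-derived stereocentre. This sets the quaternary carbinol centre cis to the neighbouring OH, which is the relationship the target needs.

**Step 8**
Reactants: **10**
Product: **11** α-hydroxy methyl ketone
Conditions: PPTS, acetone/H2O, rt
Reagents that add atoms: water, O
Why: mild hydrolysis of the enol ether gives the methyl ketone, and the acetonide, TBS ether and Z-alkene are not touched.

**Step 9**
Reactants: **11**
Product: **12** primary alcohol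
Conditions: HF·pyridine, THF/pyridine, 0 °C → rt
Reagents that add atoms: none
Why: fluoride cleaves the silyl ether under non-basic conditions, avoiding epimerisation and retro-aldol.

**Step 10**
Reactants: **12**
Product: **13** δ-keto-aldehyde
Conditions: Dess–Martin periodinane, NaHCO3, CH2Cl2, 0 °C → rt (crude aldehyde used at once)
Reagents that add atoms: none
Why: buffered mild oxidation of the primary alcohol avoids epimerising the α-alkoxy aldehyde. The trans-dioxolane is also the more stable isomer.

**Step 11**
Reactants: **13**
Product: **14** acetonide-protected cyclohexenone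
Conditions: piperidine (cat.), AcOH (cat.), benzene, 50 °C
Reagents that add atoms: none (water is lost)
Why: 6-(enolendo)-exo-trig intramolecular aldol condensation. The only enolisable α-carbon is the methyl group, because the other side of the ketone is quaternary, so ring closure is regiospecific. Dehydration gives the enone, and no new stereocentre forms.

**Step 12**
Reactants: **14**
Product: **15** Pleiogenone A
Conditions: 80% aq. AcOH, 40 °C
Reagents that add atoms: none
Why: hydrolysis of the strained trans-fused acetonide releases the trans-diol under mild acid that leaves the γ-hydroxy-enone, the tertiary α-ketol and the Z-alkene unchanged.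

## Compound list
1 | 1-decyne | CCCCCCCCC#C | starting material
2 | 1,7-dibromoheptane | BrCCCCCCCBr | starting material
3 | 1-bromoheptadec-8-yne | CCCCCCCCC#CCCCCCCCBr | intermediate
4 | (Z)-1-bromoheptadec-8-ene | CCCCCCCC/C=C\CCCCCCCBr | intermediate
5 | dimethyl 2,3-O-isopropylidene-L-tartrate | COC(=O)[C@@H]1OC(C)(C)O[C@H]1C(=O)OC | starting material
6 | hydroxy ester | COC(=O)[C@@H]1OC(C)(C)O[C@H]1CO | intermediate
7 | TBS ether | COC(=O)[C@@H]1OC(C)(C)O[C@H]1CO[Si](C)(C)C(C)(C)C | intermediate
8 | Weinreb amide | CON(C)C(=O)[C@@H]1OC(C)(C)O[C@H]1CO[Si](C)(C)C(C)(C)C | intermediate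
9 | oleoyl-type ketone | CCCCCCCC/C=C\CCCCCCCC(=O)[C@@H]1OC(C)(C)O[C@H]1CO[Si](C)(C)C(C)(C)C | intermediate
10 | tertiary alcohol enol ether | CCCCCCCC/C=C\CCCCCCC[C@](O)(C(=C)OCC)[C@@H]1OC(C)(C)O[C@H]1CO[Si](C)(C)C(C)(C)C | intermediate
11 | α-hydroxy methyl ketone (TBS) | CCCCCCCC/C=C\CCCCCCC[C@](O)(C(C)=O)[C@@H]1OC(C)(C)O[C@H]1CO[Si](C)(C)C(C)(C)C | intermediate
12 | primary alcohol | CCCCCCCC/C=C\CCCCCCC[C@](O)(C(C)=O)[C@@H]1OC(C)(C)O[C@H]1CO | intermediate
13 | δ-keto-aldehyde | CCCCCCCC/C=C\CCCCCCC[C@](O)(C(C)=O)[C@@H]1OC(C)(C)O[C@H]1C=O | intermediate
14 | enone acetonide | CCCCCCCC/C=C\CCCCCCC[C@]1(O)C(=O)C=C[C@@H]2OC(C)(C)O[C@@H]12 | intermediate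
15 | Pleiogenone A | CCCCCCCC/C=C\CCCCCCC[C@]1(O)C(=O)C=C[C@H](O)[C@H]1O | target

## Totals
- Total steps: 12.
- Longest linear sequence: 10 steps, from **5** to **15**. The chain fragment **4** is made in 2 convergent steps.

## Three steps most likely to fail
1. **Step 7 (diastereoselectivity at the quaternary carbinol).** Li or Mg chelation to the dioxolane oxygen would give the opposite epimer.
   - Fallback: reverse the order of bond construction. Close the cyclohexenone first from a chain-free α-hydroxy-ketone precursor, oxidise it to the 2,3-dione, and add the (Z)-alkenyl Grignard to the ring carbonyl. Facial bias anti to the adjacent oxygen would then set the centre.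
2. **Steps 10–11 (aldehyde/aldol).** Risks are lactol formation, epimerisation at the aldehyde α-carbon, γ-elimination, and retro-aldol.
   - Fallback: change the ring closure to ring-closing metathesis of a diene. The diene has a vinyl group at the former aldehyde carbon and a vinyl ketone on the carbinol carbon. The chain is carried as the internal alkyne and semi-hydrogenated last, so the Z-alkene is not exposed to the metathesis catalyst.
3. **Step 2 (Z-selectivity).** Over-reduction or E-isomer formation would give an inseparable mixture.
   - Fallback: discard the alkyne route. Build the Z-bromide by a non-stabilised Wittig reaction of nonylidenetriphenylphosphorane with 8-bromooctanal (or its protected form).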